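The target is an ortho,ortho'-dihydroxyaryl ketone. On ring D (the phloroglucinol ring on C4), the ketone carbon lies between two phenolic OH groups. The route rests on disconnecting the bond from this carbonyl carbon to its alpha-CH2. This leads back to the unprotected flavanyl-phloroglucinol carbaldehyde and 8-phenyloct-1-ene. In the last step a phenoxide-chelated rhodium catalyst adds the formyl C–H bond across the terminal alkene (linear hydroacylation). Both halves are joined with full atom economy, without protecting groups, and C2 and C4 stay untouched. The aldehyde stems from a catalytic asymmetric ortho-quinone methide/styrene [4+2] cycloaddition that closes ring C and sets the 2,4-cis (2S,4S) pair in one operation.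

Key step: step 7

Ring labels: ring A = benzo ring of the chromane, ring B = aryl group on C2, ring C = pyran ring, ring D = phloroglucinol ring on C4.
Assumption: step 4 is written for the phosphoramide enantiomer that delivers the (2S,4S) series (both enantiomers are equally available), and slow rotation about the C4–ring D bond gives rotamers only and is not treated as a stereo-element.

Step 1
Reactants: 1 phloroglucinol (benzene-1,3,5-triol)
Product: 2 1,3,5-tris(methoxymethoxy)benzene
Conditions: NaH (3.6 equiv), MOMCl (3.6 equiv), DMF, 0 °C to rt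
Reagents that add atoms: chloromethyl methyl ether (MOMCl), COCCl
Why: Threefold Williamson-type O-alkylation of the sodium phenoxide by the hard electrophile MOMCl should give the tris-acetal, whose OMOM groups later direct the lithiation.

Step 2
Reactants: 3 2,4-dihydroxybenzaldehyde
Product: 4 2-hydroxy-4-(methoxymethoxy)benzaldehyde
Conditions: MOMCl (1.05 equiv), K2CO3 (1.1 equiv), acetone, rt
Reagents that add atoms: chloromethyl methyl ether (MOMCl), COCCl
Why: Regioselective Williamson-type O-alkylation, because the 2-OH is tied up in a hydrogen bond to the formyl group and the mild base should therefore alkylate only the 4-OH.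

Step 3
Reactants: 2 1,3,5-tris(methoxymethoxy)benzene; 4 2-hydroxy-4-(methoxymethoxy)benzaldehyde
Product: 7 [2-hydroxy-4-(methoxymethoxy)phenyl][2,4,6-tris(methoxymethoxy)phenyl]methanol (racemic), via aryllithium 5 (not isolated), via sodium phenoxide 6 (not isolated)
Conditions: 2, n-BuLi (1.05 equiv), THF, 0 °C; separately 4, NaH (1.0 equiv), THF, 0 °C; combine at −78 °C to rt; H2O quench, neutral work-up
Reagents that add atoms: none
Why: Directed ortho-metalation between two OMOM groups, followed by 1,2-addition of the aryllithium to the aldehyde whose acidic phenol is masked as its sodium salt, should give the benzhydrol, whose racemic carbinol centre is erased in step 4.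

Step 4
Reactants: 7 [2-hydroxy-4-(methoxymethoxy)phenyl][2,4,6-tris(methoxymethoxy)phenyl]methanol; 8 4-(tert-butyldimethylsilyloxy)styrene
Product: 10 (2S,4S)-2-[4-(tert-butyldimethylsilyloxy)phenyl]-7-(methoxymethoxy)-4-[2,4,6-tris(methoxymethoxy)phenyl]chromane (2,4-cis), via ortho-quinone methide 9 (not isolated)
Conditions: 3,3'-bis(2,4,6-triisopropylphenyl)-1,1'-binaphthyl-2,2'-diyl N-(trifluoromethylsulfonyl)phosphoramide (10 mol %) in the antipode that leads to the (2S,4S) series, 8 (2 equiv), 4 Å MS, CH2Cl2, −20 °C to rt
Reagents that add atoms: none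
Why: Chiral Brønsted acid-catalysed dehydration should give the E-configured ortho-quinone methide 9, which stays hydrogen-bonded in the catalyst pocket and undergoes an inverse-electron-demand oxa-Diels–Alder reaction with the electron-rich styrene through an endo transition state, so that C2 and C4 form cis to each other while the face selection of the catalyst fixes the absolute (2S,4S) configuration.

Step 5
Reactants: 10 (2S,4S)-2-[4-(tert-butyldimethylsilyloxy)phenyl]-7-(methoxymethoxy)-4-[2,4,6-tris(methoxymethoxy)phenyl]chromane
Product: 13 2,4,6-trihydroxy-3-[(2S,4S)-7-hydroxy-2-(4-hydroxyphenyl)chroman-4-yl]benzaldehyde, via iminium chloride 11 (not isolated), via protected aldehyde 12 (not isolated)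
Conditions: POCl3 (1.3 equiv), DMF (3 equiv), MeCN, 0 °C to rt; H2O, rt; then MeOH, aq HCl (about 2 M final), 40 °C, same flask
Reagents that add atoms: N,N-dimethylformamide, CN(C)C=O; water, O
Why: Vilsmeier–Haack formylation should attack ring D, the ring with three oxygen donors and two constitutionally equivalent free positions, and the aqueous-methanolic acid that follows the iminium hydrolysis cleaves the four MOM acetals and the aryl silyl ether by acid-catalysed solvolysis, the diequatorial 2,4-cis arrangement being the thermodynamically preferred one.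

Step 6
Reactants: 14 8-bromooct-1-ene; 15 phenylmagnesium bromide
Product: 16 8-phenyloct-1-ene
Conditions: FeCl3 (5 mol %), TMEDA (1.2 equiv), THF, 0 °C, slow addition of 15
Reagents that add atoms: none
Why: Iron-catalysed Kumada-type cross-coupling of an aryl Grignard reagent with a primary alkyl bromide should form the aryl–CH2 bond and leave the remote terminal alkene untouched.

Step 7
Reactants: 13 2,4,6-trihydroxy-3-[(2S,4S)-7-hydroxy-2-(4-hydroxyphenyl)chroman-4-yl]benzaldehyde; 16 8-phenyloct-1-ene
Product: 17 1-{2,4,6-trihydroxy-3-[(2S,4S)-7-hydroxy-2-(4-hydroxyphenyl)chroman-4-yl]phenyl}-9-phenylnonan-1-one (target)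
Conditions: [Rh(cod)Cl]2 (5 mol %), (Ra,R,R)-SIPHOS-PE (spirobiindane-7,7'-diol phosphoramidite with a bis[(R)-1-phenylethyl]amino group, 10 mol %), K3PO4 (10 mol %), 16 (2 equiv), 1,4-dioxane, 80 °C, argon
Reagents that add atoms: none
Why: K3PO4 converts a catalytic part of 13 into a rhodium phenoxide through either of the two ring D hydroxyls that flank the formyl group, and the formyl C–H bond then adds oxidatively to monovalent rhodium to give a five-membered O,C-chelated acyl hydride of trivalent rhodium that resists decarbonylation. Coordination of 16, anti-Markovnikov migratory insertion into the Rh–H bond and reductive elimination from the acyl(primary alkyl) complex form the carbonyl–CH2 bond and release the catalyst. The closest known reaction type is the rhodium/phosphoramidite-catalysed linear-selective intermolecular hydroacylation of unactivated terminal alkenes with salicylaldehydes, a class that tolerates further free phenolic OH groups on the aldehyde ring. No ring is closed and no stereocentre is created, so C2 and C4 are spectators. The step needs linear over branched selectivity, which reversible branched insertion and fast reductive elimination from the linear alkyl under the bulky monodentate ligand should secure, and it needs selection among five phenols, which is secured because only an OH ortho to the formyl group can chelate. The base is catalytic and resides on the most acidic, formyl-conjugated phenol of ring D, so opening of ring C through a ring B phenoxide and a para-quinone methide, which would scramble C2, should not be triggered.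

Compound list
1 | phloroglucinol | Oc1cc(O)cc(O)c1 | starting material
2 | 1,3,5-tris(methoxymethoxy)benzene | COCOc1cc(OCOC)cc(OCOC)c1 | intermediate
3 | 2,4-dihydroxybenzaldehyde | O=Cc1ccc(O)cc1O | starting material
4 | 2-hydroxy-4-(methoxymethoxy)benzaldehyde | O=Cc1ccc(OCOC)cc1O | intermediate
5 | 2,4,6-tris(methoxymethoxy)phenyllithium | [Li]c1c(OCOC)cc(OCOC)cc1OCOC | intermediate
6 | sodium 2-formyl-5-(methoxymethoxy)phenoxide | [Na+].[O-]c1cc(OCOC)ccc1C=O | intermediate
7 | [2-hydroxy-4-(methoxymethoxy)phenyl][2,4,6-tris(methoxymethoxy)phenyl]methanol (racemic) | OC(c1ccc(OCOC)cc1O)c1c(OCOC)cc(OCOC)cc1OCOC | intermediate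
8 | 4-(tert-butyldimethylsilyloxy)styrene | C=Cc1ccc(O[Si](C)(C)C(C)(C)C)cc1 | starting material
9 | (E)-3-(methoxymethoxy)-6-[2,4,6-tris(methoxymethoxy)benzylidene]cyclohexa-2,4-dien-1-one | O=C1C=C(OCOC)C=C/C1=C\c1c(OCOC)cc(OCOC)cc1OCOC | intermediate
10 | (2S,4S)-2-[4-(tert-butyldimethylsilyloxy)phenyl]-7-(methoxymethoxy)-4-[2,4,6-tris(methoxymethoxy)phenyl]chromane | COCOc1cc(OCOC)c([C@H]2C[C@@H](c3ccc(O[Si](C)(C)C(C)(C)C)cc3)Oc3cc(OCOC)ccc32)c(OCOC)c1 | intermediate
11 | N,N-dimethyliminium chloride of aldehyde 12 | C[N+](C)=Cc1c(OCOC)cc(OCOC)c([C@H]2C[C@@H](c3ccc(O[Si](C)(C)C(C)(C)C)cc3)Oc3cc(OCOC)ccc32)c1OCOC.[Cl-] | intermediate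
12 | 3-{(2S,4S)-2-[4-(tert-butyldimethylsilyloxy)phenyl]-7-(methoxymethoxy)chroman-4-yl}-2,4,6-tris(methoxymethoxy)benzaldehyde | O=Cc1c(OCOC)cc(OCOC)c([C@H]2C[C@@H](c3ccc(O[Si](C)(C)C(C)(C)C)cc3)Oc3cc(OCOC)ccc32)c1OCOC | intermediate
13 | 2,4,6-trihydroxy-3-[(2S,4S)-7-hydroxy-2-(4-hydroxyphenyl)chroman-4-yl]benzaldehyde | O=Cc1c(O)cc(O)c([C@H]2C[C@@H](c3ccc(O)cc3)Oc3cc(O)ccc32)c1O | intermediate
14 | 8-bromooct-1-ene | C=CCCCCCCBr | starting material
15 | phenylmagnesium bromide | Br[Mg]c1ccccc1 | starting material
16 | 8-phenyloct-1-ene | C=CCCCCCCc1ccccc1 | intermediate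
17 | 1-{2,4,6-trihydroxy-3-[(2S,4S)-7-hydroxy-2-(4-hydroxyphenyl)chroman-4-yl]phenyl}-9-phenylnonan-1-one | O=C(CCCCCCCCc1ccccc1)c1c(O)cc(O)c([C@H]2C[C@@H](c3ccc(O)cc3)Oc3cc(O)ccc32)c1O | target

Total step count: 7. Longest linear sequence: 5 steps (1, 3, 4, 5, 7).

Steps most likely to fail

Step 7. Decarbonylation of the acyl rhodium hydride, sequestration of the catalyst by the polyphenol, or isomerisation of the terminal alkene may outrun productive insertion. The fallback sets out from 12, isolated after a buffered aqueous work-up (aq NaOAc) of the formylation stage of step 5, and comes back to the route at 17. Commercial (8-bromooctyl)benzene and Mg turnings in THF give 8-phenyloctylmagnesium bromide F1. This adds to the aldehyde of 12 at −78 °C to 0 °C to give the secondary carbinol F2 (both epimers, which is inconsequential). Dess–Martin oxidation gives the fully protected ketone F3. Aqueous HCl in MeOH at 40 °C then removes the four MOM groups and the silyl group to give 17. The same carbonyl–CH2 bond is thus made by polar 1,2-addition and oxidation instead of C–H activation.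

Step 4. Facial selectivity may be poor because the di-ortho-substituted ring D aryl group fits the catalyst pocket badly, and acid-induced oligomerisation of the styrene may compete. The fallback sets out from 2 (lithiated to 5 as in step 3) and comes back at 10. It sets C2 first and C4 by substrate control.
- Commercial 7-hydroxychromone is protected (MOMCl, i-Pr2NEt, CH2Cl2) as 7-(methoxymethoxy)-4H-chromen-4-one F4.
- Asymmetric 1,4-addition of commercial 4-(tert-butyldimethylsilyloxy)phenylboronic acid follows. The catalyst is [Rh(OH)(cod)]2 with the enantiomer of an electron-poor MeO-BIPHEP-type bisphosphine that leads to the S series. This gives the (S)-flavanone F5.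
- Aryllithium 5 adds to the ketone at −78 °C in the presence of anhydrous CeCl3, which suppresses enolisation and ring opening, to give the tertiary flavan-4-ol F6.
- Ionic reduction (Et3SiH, TFA, CH2Cl2, −40 °C) delivers hydride pseudo-axially to the C4 cation of the half-chair whose C2 aryl group is equatorial. Ring D therefore ends equatorial, which is the 2,4-cis compound 10.

Step 5. During the acidic stage, ionisation of the benzylic C2–O1 bond may open ring C, with epimerisation, reclosure onto a ring D hydroxyl or oligomerisation. The fallback sets out from 12, isolated after a buffered work-up of the formylation stage, and comes back at 13. It avoids protic acid altogether. TMSOTf and 2,2'-bipyridyl in MeCN (0 °C to rt) exchange the four aromatic MOM ethers for trimethylsilyl ethers in a weakly basic medium, giving the pentasilyl ether F7. KHF2 in MeOH at rt then cleaves all five aryl silyl ethers to give 13.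

Further compounds
F1 | step 7 | 8-phenyloctylmagnesium bromide | Br[Mg]CCCCCCCCc1ccccc1
F2 | step 7 | 1-(3-{(2S,4S)-2-[4-(tert-butyldimethylsilyloxy)phenyl]-7-(methoxymethoxy)chroman-4-yl}-2,4,6-tris(methoxymethoxy)phenyl)-9-phenylnonan-1-ol (both carbinol epimers) | OC(CCCCCCCCc1ccccc1)c1c(OCOC)cc(OCOC)c([C@H]2C[C@@H](c3ccc(O[Si](C)(C)C(C)(C)C)cc3)Oc3cc(OCOC)ccc32)c1OCOC
F3 | step 7 | 1-(3-{(2S,4S)-2-[4-(tert-butyldimethylsilyloxy)phenyl]-7-(methoxymethoxy)chroman-4-yl}-2,4,6-tris(methoxymethoxy)phenyl)-9-phenylnonan-1-one | O=C(CCCCCCCCc1ccccc1)c1c(OCOC)cc(OCOC)c([C@H]2C[C@@H](c3ccc(O[Si](C)(C)C(C)(C)C)cc3)Oc3cc(OCOC)ccc32)c1OCOC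
F4 | step 4 | 7-(methoxymethoxy)-4H-chromen-4-one | O=c1ccoc2cc(OCOC)ccc12
F5 | step 4 | (S)-2-[4-(tert-butyldimethylsilyloxy)phenyl]-7-(methoxymethoxy)chroman-4-one | O=C1C[C@@H](c2ccc(O[Si](C)(C)C(C)(C)C)cc2)Oc2cc(OCOC)ccc21
F6 | step 4 | (2S)-2-[4-(tert-butyldimethylsilyloxy)phenyl]-7-(methoxymethoxy)-4-[2,4,6-tris(methoxymethoxy)phenyl]chroman-4-ol (C4 configuration inconsequential) | OC1(c2c(OCOC)cc(OCOC)cc2OCOC)C[C@@H](c2ccc(O[Si](C)(C)C(C)(C)C)cc2)Oc2cc(OCOC)ccc21
F7 | step 5 | 3-{(2S,4S)-2-[4-(tert-butyldimethylsilyloxy)phenyl]-7-(trimethylsilyloxy)chroman-4-yl}-2,4,6-tris(trimethylsilyloxy)benzaldehyde | O=Cc1c(O[Si](C)(C)C)cc(O[Si](C)(C)C)c([C@H]2C[C@@H](c3ccc(O[Si](C)(C)C(C)(C)C)cc3)Oc3cc(O[Si](C)(C)C)ccc32)c1O[Si](C)(C)C
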